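## Structural features

The target is a germacrane: a ten-membered carbocycle (C1–C10; C11–C13 form the three-carbon branch on C7, C14 sits on C10, C15 on C4). It carries a Z-trisubstituted C1=C10 olefin, a trans-trisubstituted C4–C5 epoxide, a free C6 hydroxyl, a C7 isopropyl group and a C8 3,4,5-trimethoxybenzoate. Five contiguous stereocentres run from C4 to C8 (4S,5S,6R,7S,8R). The C6 oxygen, the C7 isopropyl group and the C8 ester are all cis on the ring, and the epoxide oxygen lies on the face that the C6 hydroxyl occupies when C6–H eclipses the C15 methyl. Three groups are fragile: the epoxy alcohol (transannular opening by acid, Payne rearrangement by base), the aroyl group (it can migrate from O8 to the cis-1,3 O6 under base), and the (Z,E)-cyclodeca-1,5-diene of every pre-epoxide intermediate (Cope rearrangement on heating). The real difficulty is a medium ring with a Z olefin combined with the all-cis C6/C7/C8 triad, which no simple conformational bias of a ten-membered ring provides. The key step exploits the C6 carbinol: it is allylic to C4=C5 and bonded to C7, which bears the C11–C13 branch. That is the pattern left by a [2,3]-Wittig shift of an ether oxygen bridging C6 and C12 in a thirteen-membered ring. Analysis of that shift (step 15) indicates that the C8 oxygen should end trans to the new C7 branch, so the route carries C8 as its epimer through the ring contraction and inverts it when the ester is introduced.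

## Logic of the disconnections

31 to 30: the C4–O and C5–O bonds of the epoxide are cut last. The epoxide is the most fragile group and lies syn to the C6 hydroxyl, so a hydroxyl-directed epoxidation can deliver it. Two stereocentres and all epoxide-related lability vanish from every earlier compound. The forward step must choose C4=C5 over C1=C10 and the correct face, both through the free hydroxyl of 30.

30 to 29 to 27 + 28: the C8–O bond is cut with inversion, after O6 is masked. The ring contraction should place O8 trans to the C7 branch, so the ester has to arrive by displacement at C8. Esterification and stereochemical correction then cost one step. The demands are an SN2 reaction at a hindered ring carbon and an O6 protecting group that leaves under neutral conditions, because base could move the aroyl group to O6.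

27 to 26 to 25 to 24: no skeletal bond is cut; the O8 silyl group is restored, the O6 PMB group removed and the isopropyl group traced to isopropenyl. This leads back to the direct product of the sigmatropic step. The forward demands are hydrogenation of the 1,1-disubstituted olefin only, and protection of O6 before O8 is freed.

24 to 22 (key): the C6–C7 bond is cut and C12 is reconnected to O6. The ten-membered carbocycle with two new stereocentres becomes a thirteen-membered ether with one stereocentre and three olefins of fixed geometry. The forward step needs regioselective deprotonation at C6, a cis-fused envelope, and facial control by C8. Two design points follow. An arylmethyl ether on O8 is excluded, because it would be an allyl benzyl ether with acidic benzylic protons and would undergo its own Wittig shift; a TIPS ether is used. C8 is carried as the S epimer, because the 8R ether could reach the all-cis triad only with its oxygen in the allylically strained in-plane position or with C9 anti to the incoming C6.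

22 to 21 to 20 to 18: the C6–O bond is cut (Williamson). The macrocycle becomes an open-chain triene. The forward steps need high dilution and differentiation of the two primary allylic oxygens: C6 as chloride, O12 as a TBS ether removable beside the secondary TIPS ether.

18 to 15: the C4–C15 and C5–C6 bonds are cut, taking the E-trisubstituted allylic alcohol back to a terminal alkyne. The forward syn-carbometalation must be regio- and stereoselective and must tolerate two allylic silyl ethers.

15 to 14 to 9 + 13: the C7–C8 bond is cut. The only stereocentre that enters the key step is made here. The forward step needs an enantioselective alkenyl addition that keeps the Z geometry and works without base, because 9 is a β,γ-unsaturated aldehyde.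

13 to 12 to 10: the C11–C13 and C7–I bonds are cut. A chelation-controlled anti-carbomagnesiation of 10 fixes the Z geometry that later places C8 cis to C12.

9 to 8 to 7 to 4 + 5: the C2–C3 bond is cut, an alkylation of 6 (made from 5) by the allylic chloride 4. The forward step needs SN2 substitution without allylic transposition or loss of the Z geometry.

4 to 3 to 2 to 1: no skeletal bond is cut; the Z geometry of C1=C10 is taken from the ring of 1. The forward steps must tell the allylic hydroxyl of 2 from the homoallylic one.

## Other disconnections considered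

Alternative 1: This cut removes three ring bonds at once (C2–C3, C6–C7, C8–C9) and returns isoprene A2, the silyl dienol ether A3 and the alkynylboronate A4. In the forward step, zerovalent nickel (Ni(cod)2 with a chiral ligand) would couple A2 and A3 oxidatively, insert A4 and close the ring by reductive elimination to the cyclodecatriene A1.
- In its favour: no other plan is as convergent. The carbocycle, both trisubstituted olefins, the C6 oxygen and handles at C7 and C8 would arise in one operation from small feedstocks. On step economy it is clearly the better plan. A syn-hydrogenation of C7=C8 followed by stereoretentive C–B oxidation would in principle give the 7,8-cis relation directly, where the chosen plan needs an inversion.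
- Against it here: the cross-coupling of two different 2-substituted dienes must beat both homodimerisations and control orientation twice. The olefin geometries are set by the metallacycle, not by design. Enantiocontrol at C6 has no close precedent for three different partners. The later hydrogenation would have to select the most hindered, tetrasubstituted olefin beside two trisubstituted ones.
- Comparison: structurally, A1 still lacks two of the three carbinol-region stereocentres, whereas the ring contraction sets C6 and C7 while the ring forms. Mechanistically, the nickel step would be new chemistry, whereas the sigmatropic shift belongs to a known class. In step count the alternative wins by a wide margin if it can be made to work.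

Alternative 2: This cut opens C1–C2 and returns the open-chain iodo diene A6. In the forward step, 9-BBN-H would add to the terminal C2=C3 alkene, and the C2 alkylborane would couple with the Z-alkenyl iodide under PdCl2(dppf) and Cs2CO3 to give A5, the TBS ether of 30.
- In its favour: the C6–C8 triad would be built in an open chain by aldol-type reactions of established reliability, with the aryl ester already in place and C8 in its final configuration. Neither transannular stereocontrol nor an inversion is needed, and on this point it is better than the chosen plan. The Z geometry is transferred with retention. Only desilylation and directed epoxidation would remain, a shorter end game than the chosen one.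
- Against it here: end-to-end closure of a strained ten-membered (Z,E)-diene by sp3–sp2 coupling competes with protodeboronation, β-hydride elimination and oligomerisation. The hydroboration must pick the terminal alkene of a 1,3-diene next to an allylic silyl ether. Aqueous base and heat act on an aryl ester.
- Comparison: on structure it is equal or better, since every stereocentre is fixed before cyclisation. On mechanism the chosen plan is the safer ring synthesis: it closes an unstrained thirteen-membered ether and lets strain build during a concerted contraction, while the alternative must overcome the strain in the bond-forming event. On step economy the two are about equal.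

Alternative 3: This cut reconnects C5 to C10 and returns the cis-fused decalin A8 (C5 tertiary alcohol, C1 mesylate). In the forward step, KOtBu would form the C5 alkoxide; the C5–C10 bond, anti-periplanar to C1–O, would break, giving the C5 ketone and the Z-C1=C10 olefin of A7.
- In its favour: the fragmentation is classical and stereoelectronically strict. The Z geometry follows from the relative configuration of C1 and C10. The C6–C8 centres would be set on a chair with a predictable bias and without inversion, which is better than the chosen plan on stereochemical predictability. Like the chosen plan, it avoids a direct medium-ring closure, so the two are equal there.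
- Against it here: A8 needs seven stereocentres, three of which are destroyed. A7 carries a C5 ketone and a C4 tertiary silyl ether that must still become the trans epoxide (reduction, activation, closure with inversion) next to the enolisable C6 centre. The PMB-to-ester exchange at C8 is still ahead. Strong base beside silyl groups on neighbouring oxygens invites silyl migration.
- Comparison: on mechanism the key step is more secure than the sigmatropic shift. On structure, the oxidation pattern of A7 is further from the target than that of 24. On step economy it is clearly the longest of the four plans.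

Key step: step 15

Assumption 1: germacrane numbering is used for all compounds, open-chain ones included; the CIP descriptors at C6 and C7 change with the groups on O6 and O8 although these centres are not touched after step 15.
Assumption 2: the ligand enantiomer in step 9 is chosen to give the 4S carbinol; the sense of induction would be confirmed by MTPA-ester analysis.

Step 1
Reactants: 1 4-methyl-5,6-dihydro-2H-pyran-2-one
Product: 2 (2Z)-3-methylpent-2-ene-1,5-diol
Conditions: i-Bu2AlH (3.2 equiv), CH2Cl2, −78 → 0 °C; aq potassium sodium tartrate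
Reagents that add atoms: none
Why: Hydride reduction of the unsaturated lactone (ester to lactol to enal to allylic alcohol, 1,2-mode); the Z geometry is fixed because both olefin substituents were ring members.

Step 2
Reactants: 2 (2Z)-3-methylpent-2-ene-1,5-diol
Product: 3 (3Z)-5-chloro-3-methylpent-3-en-1-ol
Conditions: NCS, Me2S, CH2Cl2, −20 → 0 °C
Reagents that add atoms: N-chlorosuccinimide, ClN1C(=O)CCC1=O
Why: Corey–Kim chlorination; only the allylic alkoxysulfonium salt is displaced by chloride (SN2, geometry kept), the saturated hydroxyl is returned on work-up. The product is used at once because it can cyclise to a dihydropyran.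

Step 3
Reactants: 3 (3Z)-5-chloro-3-methylpent-3-en-1-ol
Product: 4 tert-butyl{[(3Z)-5-chloro-3-methylpent-3-en-1-yl]oxy}dimethylsilane
Conditions: TBSCl, imidazole, CH2Cl2, 0 °C → rt
Reagents that add atoms: tert-butyldimethylsilyl chloride, CC(C)(C)[Si](C)(C)Cl
Why: Standard silylation; it removes the internal nucleophile before the organolithium step.

Step 4
Reactants: 4 tert-butyl{[(3Z)-5-chloro-3-methylpent-3-en-1-yl]oxy}dimethylsilane; 5 trimethyl(prop-1-yn-1-yl)silane
Product: 7 tert-butyldimethyl{[(3Z)-3-methyl-8-(trimethylsilyl)oct-3-en-7-yn-1-yl]oxy}silane, via 3-lithio-1-(trimethylsilyl)propyne 6 (not isolated)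
Conditions: 5, n-BuLi, THF, −78 → −20 °C; then 4, −78 °C → rt
Reagents that add atoms: none
Why: SN2 alkylation of a silyl-stabilised propargyl anion by a primary allylic chloride (C2–C3 bond); the silyl group directs reaction to the propargylic carbon and the Z olefin is not involved.

Step 5
Reactants: 7 tert-butyldimethyl{[(3Z)-3-methyl-8-(trimethylsilyl)oct-3-en-7-yn-1-yl]oxy}silane
Product: 8 (3Z)-3-methyloct-3-en-7-yn-1-ol
Conditions: Bu4NF (2.5 equiv), THF, 0 °C → rt
Reagents that add atoms: none
Why: Fluoride cleaves both the O–Si and the alkynyl C–Si bond in one operation.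

Step 6
Reactants: 8 (3Z)-3-methyloct-3-en-7-yn-1-ol
Product: 9 (3Z)-3-methyloct-3-en-7-ynal
Conditions: Dess–Martin periodinane, NaHCO3, CH2Cl2, 0 °C; used crude
Reagents that add atoms: none
Why: Dess–Martin oxidation under buffered, non-basic conditions, so the β,γ-unsaturated aldehyde should not move into conjugation.

Step 7
Reactants: 10 prop-2-yn-1-ol
Product: 12 (2Z)-3-iodo-2-methylprop-2-en-1-ol, via alkenylmagnesium alkoxide 11 (not isolated)
Conditions: MeMgBr (2.5 equiv), CuI (10 mol%), THF, −10 °C → rt; then I2, −78 → 0 °C
Reagents that add atoms: methylmagnesium bromide, C[Mg]Br; iodine, II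
Why: Copper-catalysed anti-carbomagnesiation of a propargylic alkoxide; chelation keeps magnesium cis to the CH2O group, and iodinolysis with retention gives the Z iodide.

Step 8
Reactants: 12 (2Z)-3-iodo-2-methylprop-2-en-1-ol
Product: 13 tert-butyl{[(2Z)-3-iodo-2-methylprop-2-en-1-yl]oxy}dimethylsilane
Conditions: TBSCl, imidazole, CH2Cl2, 0 °C → rt
Reagents that add atoms: tert-butyldimethylsilyl chloride, CC(C)(C)[Si](C)(C)Cl
Why: Standard silylation of the primary alcohol; the TBS group can later be removed beside a secondary TIPS ether.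

Step 9
Reactants: 9 (3Z)-3-methyloct-3-en-7-ynal; 13 tert-butyl{[(2Z)-3-iodo-2-methylprop-2-en-1-yl]oxy}dimethylsilane
Product: 14 (2Z,4S,6Z)-1-[(tert-butyldimethylsilyl)oxy]-2,6-dimethylundeca-2,6-dien-10-yn-4-ol
Conditions: CrCl2 (10 mol%), N-[2-(4-isopropyl-4,5-dihydrooxazol-2-yl)-6-methylphenyl]methanesulfonamide (11 mol%, the enantiomer that delivers 4S), Et3N, NiCl2·2,9-dimethyl-1,10-phenanthroline (2 mol%), Mn, Cp2ZrCl2, LiCl, MeCN, rt
Reagents that add atoms: none
Why: Catalytic asymmetric Nozaki–Hiyama–Kishi coupling (C7–C8 bond). Zerovalent nickel activates the C–I bond with retention of the Z geometry, and the alkenyl trivalent chromium species bound to the chiral sulfonamide adds to one aldehyde face to set C8 (4S in this chain). The medium is non-basic, so 9 should not isomerise.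

Step 10
Reactants: 14 (2Z,4S,6Z)-1-[(tert-butyldimethylsilyl)oxy]-2,6-dimethylundeca-2,6-dien-10-yn-4-ol
Product: 15 (2Z,4S,6Z)-1-[(tert-butyldimethylsilyl)oxy]-2,6-dimethyl-4-[(triisopropylsilyl)oxy]undeca-2,6-dien-10-yne
Conditions: i-Pr3SiOTf, 2,6-lutidine, CH2Cl2, −78 → 0 °C
Reagents that add atoms: triisopropylsilyl trifluoromethanesulfonate, CC(C)[Si](C(C)C)(C(C)C)OS(=O)(=O)C(F)(F)F
Why: Silylation of the secondary allylic alcohol. TIPS has no acidic α-protons, resists migration to a neighbouring alkoxide and is bulky enough to steer steps 14 and 15.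

Step 11
Reactants: 15 (2Z,4S,6Z)-1-[(tert-butyldimethylsilyl)oxy]-2,6-dimethyl-4-[(triisopropylsilyl)oxy]undeca-2,6-dien-10-yne
Product: 18 (2E,6Z,9S,10Z)-12-[(tert-butyldimethylsilyl)oxy]-3,7,11-trimethyl-9-[(triisopropylsilyl)oxy]dodeca-2,6,10-trien-1-ol, via alkenyldimethylalane 16 (not isolated), via lithium alkenylalanate 17 (not isolated)
Conditions: Me3Al (3 equiv), Cp2ZrCl2 (25 mol%), H2O (1 equiv), CH2Cl2, −20 → 0 °C; then n-BuLi, THF, −78 °C; (CH2O)n, −78 °C → rt
Reagents that add atoms: trimethylaluminium, C[Al](C)C; formaldehyde (from paraformaldehyde), C=O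
Why: Zirconium-catalysed syn-carboalumination of the terminal alkyne (Negishi) puts methyl on C4 and aluminium on C5. Hydroxymethylation of the derived alanate with retention gives the E-trisubstituted allylic alcohol; the trisubstituted olefins and silyl ethers are spectators.

Step 12
Reactants: 18 (2E,6Z,9S,10Z)-12-[(tert-butyldimethylsilyl)oxy]-3,7,11-trimethyl-9-[(triisopropylsilyl)oxy]dodeca-2,6,10-trien-1-ol
Product: 20 (2Z,4S,6Z,10E)-1-[(tert-butyldimethylsilyl)oxy]-12-chloro-2,6,10-trimethyl-4-[(triisopropylsilyl)oxy]dodeca-2,6,10-triene, via allylic mesylate 19 (not isolated)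
Conditions: MsCl, 2,4,6-collidine, LiCl, DMF, 0 °C
Reagents that add atoms: lithium chloride, [Li+].[Cl-]
Why: Mesylation and in-situ SN2 displacement by chloride at the primary allylic carbon, without allylic transposition and under conditions that leave silyl ethers intact.

Step 13
Reactants: 20 (2Z,4S,6Z,10E)-1-[(tert-butyldimethylsilyl)oxy]-12-chloro-2,6,10-trimethyl-4-[(triisopropylsilyl)oxy]dodeca-2,6,10-triene
Product: 21 (2Z,4S,6Z,10E)-12-chloro-2,6,10-trimethyl-4-[(triisopropylsilyl)oxy]dodeca-2,6,10-trien-1-ol
Conditions: HF·pyridine, pyridine, THF, 0 °C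
Reagents that add atoms: none
Why: Selective desilylation; a primary TBS ether is cleaved far faster than a secondary TIPS ether, and the allylic chloride is inert to buffered HF.

Step 14
Reactants: 21 (2Z,4S,6Z,10E)-12-chloro-2,6,10-trimethyl-4-[(triisopropylsilyl)oxy]dodeca-2,6,10-trien-1-ol
Product: 22 (3Z,5S,7Z,11E)-3,7,11-trimethyl-5-[(triisopropylsilyl)oxy]-1-oxacyclotrideca-3,7,11-triene
Conditions: NaH, Bu4NI (cat.), THF, 45 °C, slow addition to 2 mM
Reagents that add atoms: none
Why: Intramolecular Williamson etherification; the C12 alkoxide displaces the primary allylic C6 chloride (via the iodide formed in situ) to close the thirteen-membered ether. High dilution disfavours oligomers and the TIPS group should not migrate to the neighbouring alkoxide.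

Step 15
Reactants: 22 (3Z,5S,7Z,11E)-3,7,11-trimethyl-5-[(triisopropylsilyl)oxy]-1-oxacyclotrideca-3,7,11-triene
Product: 24 (1(10)Z,4E,6S,7S,8S)-8-[(triisopropylsilyl)oxy]germacra-1(10),4,11-trien-6-ol, via C6-lithiated ether 23 (not isolated)
Conditions: n-BuLi (3 equiv), THF–hexane, −78 → −20 °C; aq NH4Cl
Reagents that add atoms: none
Why: n-BuLi removes a C6 proton (α to the ring oxygen, allylic to C4=C5) to give 23, which undergoes a concerted suprafacial [2,3]-sigmatropic shift through a five-membered envelope (C6, O, C12, C11, C7): C6–C7 forms, C12–O breaks and C11=C12 appears as the isopropenyl group. The closest known reaction type is the [2,3]-Wittig rearrangement of bis-allylic ethers, including its use to contract thirteen-membered diallylic ethers to ten-membered homoallylic alcohols. The ten-membered carbocycle is closed by ring contraction, the new bond forming across the thirteen-membered ring within a five-atom sigmatropic array, not by an end-to-end cyclisation. C6/C7: the Z geometry of C7=C11 (C8 cis to the C12–O arm) and the exo position of the C5 alkenyl group on the envelope give a cis-fused transition state and hence the cis relation of 6-OH and 7-isopropenyl. C7/C8: A1,3 strain with the C12 methylene holds C8–H in the olefin plane, the tether forces C9 onto the face from which C6 arrives, and the bulky, electron-withdrawing OTIPS group lies anti to the forming bond; this should give C6 and C7 as in the target with O8 trans to the new branch, which is why 22 is the 8S epimer and C8 is inverted in step 19. Regioselectivity: C6–H is flanked only by the C5 methine, whereas the C12 methylene is screened by the C11 methyl and the cis C8–OTIPS group, and a shift from C12 would have to create a quaternary centre at C4. Low temperature and the lithium counter-ion should suppress the [1,2]-shift and an anionic oxy-Cope reaction of the product alkoxide; Z-C1=C10 and E-C4=C5 are carried through unchanged.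

Step 16
Reactants: 24 (1(10)Z,4E,6S,7S,8S)-8-[(triisopropylsilyl)oxy]germacra-1(10),4,11-trien-6-ol
Product: 25 (1(10)Z,4E,6S,7S,8S)-8-[(triisopropylsilyl)oxy]germacra-1(10),4-dien-6-ol
Conditions: H2 (1 atm), RhCl(PPh3)3 (10 mol%), benzene–EtOH, rt
Reagents that add atoms: none
Why: Homogeneous hydrogenation with RhCl(PPh3)3 reduces the 1,1-disubstituted olefin and should leave the two trisubstituted ring olefins; it also removes the 1,5-dien-3-ol motif before any alkoxide is formed.

Step 17
Reactants: 25 (1(10)Z,4E,6S,7S,8S)-8-[(triisopropylsilyl)oxy]germacra-1(10),4-dien-6-ol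
Product: 26 (1(10)Z,4E,6S,7S,8S)-6-[(4-methoxybenzyl)oxy]-8-[(triisopropylsilyl)oxy]germacra-1(10),4-diene
Conditions: NaH, 4-MeOC6H4CH2Cl, Bu4NI (cat.), DMF, 0 °C → rt
Reagents that add atoms: 4-methoxybenzyl chloride, COc1ccc(CCl)cc1
Why: Williamson benzylation of the C6 alkoxide; PMB can be introduced now that no carbanion chemistry remains, and it leaves later under neutral oxidative conditions.

Step 18
Reactants: 26 (1(10)Z,4E,6S,7S,8S)-6-[(4-methoxybenzyl)oxy]-8-[(triisopropylsilyl)oxy]germacra-1(10),4-diene
Product: 27 (1(10)Z,4E,6S,7R,8S)-6-[(4-methoxybenzyl)oxy]germacra-1(10),4-dien-8-ol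
Conditions: Bu4NF, THF, rt → 40 °C
Reagents that add atoms: none
Why: Fluoride cleavage of the secondary TIPS ether; the temperature stays well below that of a Cope rearrangement.

Step 19
Reactants: 27 (1(10)Z,4E,6S,7R,8S)-6-[(4-methoxybenzyl)oxy]germacra-1(10),4-dien-8-ol; 28 3,4,5-trimethoxybenzoic acid
Product: 29 (1(10)Z,4E,6S,7R,8R)-6-[(4-methoxybenzyl)oxy]germacra-1(10),4-dien-8-yl 3,4,5-trimethoxybenzoate
Conditions: 28 (4 equiv), PPh3, DIAD, toluene, 0 °C → rt
Reagents that add atoms: none
Why: Mitsunobu esterification; the carboxylate displaces the alkoxyphosphonium group of 27 with inversion (SN2), turning the 7,8-trans carbinol into the all-cis ester. The closest analogy is the inversion of menthol-type alcohols flanked by an isopropyl-bearing carbon.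

Step 20
Reactants: 29 (1(10)Z,4E,6S,7R,8R)-6-[(4-methoxybenzyl)oxy]germacra-1(10),4-dien-8-yl 3,4,5-trimethoxybenzoate
Product: 30 (1(10)Z,4E,6S,7S,8R)-6-hydroxygermacra-1(10),4-dien-8-yl 3,4,5-trimethoxybenzoate
Conditions: DDQ, CH2Cl2–pH 7 buffer, 0 °C
Reagents that add atoms: none
Why: Oxidative cleavage of the PMB ether under neutral conditions, so the aroyl group should not migrate from O8 to the cis O6.

Step 21
Reactants: 30 (1(10)Z,4E,6S,7S,8R)-6-hydroxygermacra-1(10),4-dien-8-yl 3,4,5-trimethoxybenzoate
Product: 31 (1(10)Z,4S,5S,6R,7S,8R)-4,5-epoxy-6-hydroxygermacr-1(10)-en-8-yl 3,4,5-trimethoxybenzoate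
Conditions: VO(acac)2 (5 mol%), t-BuOOH, CH2Cl2, 0 °C
Reagents that add atoms: tert-butyl hydroperoxide, CC(C)(C)OO
Why: Hydroxyl-directed epoxidation; the vanadium alkoxide of O6 delivers oxygen only to the allylic C4=C5 olefin. With C6–H eclipsing the C15 methyl (A1,3 strain) the hydroxyl sits on the outer face of the E olefin and the ring on the inner face, so oxygen should arrive syn to O6 and give 4S,5S.

Compound list

1 | 4-methyl-5,6-dihydro-2H-pyran-2-one | CC1=CC(=O)OCC1 | starting material
2 | (2Z)-3-methylpent-2-ene-1,5-diol | OC/C=C(C)\CCO | intermediate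
3 | (3Z)-5-chloro-3-methylpent-3-en-1-ol | ClC/C=C(C)\CCO | intermediate
4 | tert-butyl{[(3Z)-5-chloro-3-methylpent-3-en-1-yl]oxy}dimethylsilane | ClC/C=C(C)\CCO[Si](C)(C)C(C)(C)C | intermediate
5 | trimethyl(prop-1-yn-1-yl)silane | CC#C[Si](C)(C)C | starting material
6 | 3-lithio-1-(trimethylsilyl)propyne (formed in the flask) | [Li]CC#C[Si](C)(C)C | intermediate
7 | tert-butyldimethyl{[(3Z)-3-methyl-8-(trimethylsilyl)oct-3-en-7-yn-1-yl]oxy}silane | C[Si](C)(C)C#CCC/C=C(C)\CCO[Si](C)(C)C(C)(C)C | intermediate
8 | (3Z)-3-methyloct-3-en-7-yn-1-ol | C#CCC/C=C(C)\CCO | intermediate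
9 | (3Z)-3-methyloct-3-en-7-ynal | C#CCC/C=C(C)\CC=O | intermediate
10 | prop-2-yn-1-ol | C#CCO | starting material
11 | bromomagnesium (2Z)-3-(bromomagnesio)-2-methylprop-2-en-1-olate (formed in the flask) | Br[Mg]OC/C(C)=C\[Mg]Br | intermediate
12 | (2Z)-3-iodo-2-methylprop-2-en-1-ol | OC/C(C)=C\I | intermediate
13 | tert-butyl{[(2Z)-3-iodo-2-methylprop-2-en-1-yl]oxy}dimethylsilane | CC(C)(C)[Si](C)(C)OC/C(C)=C\I | intermediate
14 | (2Z,4S,6Z)-1-[(tert-butyldimethylsilyl)oxy]-2,6-dimethylundeca-2,6-dien-10-yn-4-ol | CC(C)(C)[Si](C)(C)OC/C(C)=C\[C@@H](O)C/C(C)=C\CCC#C | intermediate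
15 | (2Z,4S,6Z)-1-[(tert-butyldimethylsilyl)oxy]-2,6-dimethyl-4-[(triisopropylsilyl)oxy]undeca-2,6-dien-10-yne | CC(C)(C)[Si](C)(C)OC/C(C)=C\[C@@H](O[Si](C(C)C)(C(C)C)C(C)C)C/C(C)=C\CCC#C | intermediate
16 | (E)-alkenyldimethylalane from 15, Al on C5, methyl on C4 (formed in the flask) | CC(C)(C)[Si](C)(C)OC/C(C)=C\[C@@H](O[Si](C(C)C)(C(C)C)C(C)C)C/C(C)=C\CC/C(C)=C/[Al](C)C | intermediate
17 | lithium butyl(dimethyl)alkenylalanate from 16 (formed in the flask) | CC(C)(C)[Si](C)(C)OC/C(C)=C\[C@@H](O[Si](C(C)C)(C(C)C)C(C)C)C/C(C)=C\CC/C(C)=C/[Al-](C)(C)CCCC.[Li+] | intermediate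
18 | (2E,6Z,9S,10Z)-12-[(tert-butyldimethylsilyl)oxy]-3,7,11-trimethyl-9-[(triisopropylsilyl)oxy]dodeca-2,6,10-trien-1-ol | CC(C)(C)[Si](C)(C)OC/C(C)=C\[C@@H](O[Si](C(C)C)(C(C)C)C(C)C)C/C(C)=C\CC/C(C)=C/CO | intermediate
19 | methanesulfonate of 18 (formed in the flask) | CC(C)(C)[Si](C)(C)OC/C(C)=C\[C@@H](O[Si](C(C)C)(C(C)C)C(C)C)C/C(C)=C\CC/C(C)=C/COS(C)(=O)=O | intermediate
20 | (2Z,4S,6Z,10E)-1-[(tert-butyldimethylsilyl)oxy]-12-chloro-2,6,10-trimethyl-4-[(triisopropylsilyl)oxy]dodeca-2,6,10-triene | CC(C)(C)[Si](C)(C)OC/C(C)=C\[C@@H](O[Si](C(C)C)(C(C)C)C(C)C)C/C(C)=C\CC/C(C)=C/CCl | intermediate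
21 | (2Z,4S,6Z,10E)-12-chloro-2,6,10-trimethyl-4-[(triisopropylsilyl)oxy]dodeca-2,6,10-trien-1-ol | OC/C(C)=C\[C@@H](O[Si](C(C)C)(C(C)C)C(C)C)C/C(C)=C\CC/C(C)=C/CCl | intermediate
22 | (3Z,5S,7Z,11E)-3,7,11-trimethyl-5-[(triisopropylsilyl)oxy]-1-oxacyclotrideca-3,7,11-triene (ether oxygen links germacrane C6 and C12; 8S) | O1C/C(C)=C\[C@@H](O[Si](C(C)C)(C(C)C)C(C)C)C/C(C)=C\CC/C(C)=C/C1 | intermediate
23 | 13-lithio derivative of 22, lithium on germacrane C6 (formed in the flask) | O1C/C(C)=C\[C@@H](O[Si](C(C)C)(C(C)C)C(C)C)C/C(C)=C\CC/C(C)=C/C1[Li] | intermediate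
24 | (1(10)Z,4E,6S,7S,8S)-8-[(triisopropylsilyl)oxy]germacra-1(10),4,11-trien-6-ol (6-OH and 7-isopropenyl cis, 8-OTIPS trans to both) | CC(C)[Si](C(C)C)(C(C)C)O[C@H]1C/C(C)=C\CC/C(C)=C/[C@H](O)[C@@H]1C(C)=C | intermediate
25 | (1(10)Z,4E,6S,7S,8S)-8-[(triisopropylsilyl)oxy]germacra-1(10),4-dien-6-ol | CC(C)[Si](C(C)C)(C(C)C)O[C@H]1C/C(C)=C\CC/C(C)=C/[C@H](O)[C@@H]1C(C)C | intermediate
26 | (1(10)Z,4E,6S,7S,8S)-6-[(4-methoxybenzyl)oxy]-8-[(triisopropylsilyl)oxy]germacra-1(10),4-diene | CC(C)[Si](C(C)C)(C(C)C)O[C@H]1C/C(C)=C\CC/C(C)=C/[C@H](OCc2ccc(OC)cc2)[C@@H]1C(C)C | intermediate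
27 | (1(10)Z,4E,6S,7R,8S)-6-[(4-methoxybenzyl)oxy]germacra-1(10),4-dien-8-ol | O[C@H]1C/C(C)=C\CC/C(C)=C/[C@H](OCc2ccc(OC)cc2)[C@@H]1C(C)C | intermediate
28 | 3,4,5-trimethoxybenzoic acid | COc1cc(C(=O)O)cc(OC)c1OC | starting material
29 | (1(10)Z,4E,6S,7R,8R)-6-[(4-methoxybenzyl)oxy]germacra-1(10),4-dien-8-yl 3,4,5-trimethoxybenzoate | COc1cc(C(=O)O[C@@H]2C/C(C)=C\CC/C(C)=C/[C@H](OCc3ccc(OC)cc3)[C@@H]2C(C)C)cc(OC)c1OC | intermediate
30 | (1(10)Z,4E,6S,7S,8R)-6-hydroxygermacra-1(10),4-dien-8-yl 3,4,5-trimethoxybenzoate | COc1cc(C(=O)O[C@@H]2C/C(C)=C\CC/C(C)=C/[C@H](O)[C@@H]2C(C)C)cc(OC)c1OC | intermediate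
31 | (1(10)Z,4S,5S,6R,7S,8R)-4,5-epoxy-6-hydroxygermacr-1(10)-en-8-yl 3,4,5-trimethoxybenzoate (CNP0260213.11) | COc1cc(C(=O)O[C@@H]2C/C(C)=C\CC[C@]3(C)O[C@H]3[C@H](O)[C@@H]2C(C)C)cc(OC)c1OC | target

Total step count: 21 steps. Longest linear sequence: 19 steps (steps 1–6 and 9–21, from 1); the side branch is steps 7–8 from 10.

Least certain steps

Step 15 (key step). The most likely failure is attack of C6 on the other face of C7=C11 relative to C8, with C9 anti and the silyloxy group gauche to the new bond. From 22 this would give the mirror-image C6/C7 pair and lead into the wrong series. Deprotonation at C12 or a [1,2]-shift on warming are lesser risks. The fallback turns the stereochemical plan round instead of the conditions. It sets out from 9 and 13: the coupling of step 9 is run with the enantiomeric ligand to give the 4R alcohol F1. F1 is taken through the operations of steps 10–14: the TIPS ether F2, the allylic alcohol F3, the chloride F4, the hydroxy chloride F5 and the 5R macrocyclic ether F6. Ring contraction of F6 with the silyloxy group on the side of the incoming carbon would then give the all-cis alcohol F7. Hydrogenation gives F8, benzylation the PMB ether F9, and desilylation the 8R alcohol F10. F10 is acylated with retention (3,4,5-trimethoxybenzoyl chloride, DMAP, pyridine) and the route is rejoined at 29.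

Step 9. The most likely failures are insufficient enantioselection with an α-unbranched aldehyde and drift of the β,γ-olefin of 9 into conjugation before coupling. The fallback replaces catalyst control by a reagent-controlled reduction. It sets out from 9 and 13: coupling with NiCl2/CrCl2 without ligand gives the racemic alcohol F11, buffered Dess–Martin oxidation gives the enone F12, and CBS reduction with the (R)-oxazaborolidine and catecholborane at −78 °C returns to the route at 14.

Step 14. The most likely failures are oligomerisation in place of ring closure, and transfer of the silyl group from O8 to the neighbouring C12 alkoxide followed by closure of a smaller ether. The fallback reverses the polarity of the etherification so that the remote, unhindered C6 alkoxide is the nucleophile. It sets out from 18: acetylation gives the acetate F13, HF·pyridine frees O12 to give the hydroxy acetate F14, MsCl/LiCl gives the C12 chloride F15, and i-Bu2AlH at −78 °C removes the acetate to give the hydroxy chloride F16. Cyclisation of F16 with NaH at high dilution returns to the route at 22.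

Step 19. The most likely failure is slow displacement at the hindered C8 by a carboxylic acid of ordinary acidity, leading to recovered alcohol or elimination towards C9. The fallback is a redox inversion in place of the SN2 reaction. It sets out from 27: Dess–Martin oxidation gives the C8 ketone F17; LiBH(s-Bu)3 at −78 °C should deliver hydride from the face away from the C7 isopropyl group (as in the reduction of menthone to neomenthol) to give the 8R alcohol F10. Acylation with 3,4,5-trimethoxybenzoyl chloride and DMAP returns to the route at 29.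

Step 21. The most likely failures are poor facial selectivity if the ring does not hold the C6–H-eclipsed conformer, and acid-promoted opening of the epoxy alcohol. The fallback replaces substrate direction by reagent control at the protected stage. It sets out from 29: Shi epoxidation with the L-sorbose-derived enantiomer of the fructose-based ketone and KHSO5 in buffered MeCN–dimethoxymethane–water is selective for E-trisubstituted over Z olefins and should give the 4S,5S epoxide F18. DDQ removal of the PMB group then returns to the route at 31.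

Further compounds

F1 | step 15 | (2Z,4R,6Z)-1-[(tert-butyldimethylsilyl)oxy]-2,6-dimethylundeca-2,6-dien-10-yn-4-ol | CC(C)(C)[Si](C)(C)OC/C(C)=C\[C@H](O)C/C(C)=C\CCC#C
F2 | step 15 | (2Z,4R,6Z)-1-[(tert-butyldimethylsilyl)oxy]-2,6-dimethyl-4-[(triisopropylsilyl)oxy]undeca-2,6-dien-10-yne | CC(C)(C)[Si](C)(C)OC/C(C)=C\[C@H](O[Si](C(C)C)(C(C)C)C(C)C)C/C(C)=C\CCC#C
F3 | step 15 | (2E,6Z,9R,10Z)-12-[(tert-butyldimethylsilyl)oxy]-3,7,11-trimethyl-9-[(triisopropylsilyl)oxy]dodeca-2,6,10-trien-1-ol | CC(C)(C)[Si](C)(C)OC/C(C)=C\[C@H](O[Si](C(C)C)(C(C)C)C(C)C)C/C(C)=C\CC/C(C)=C/CO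
F4 | step 15 | (2Z,4R,6Z,10E)-1-[(tert-butyldimethylsilyl)oxy]-12-chloro-2,6,10-trimethyl-4-[(triisopropylsilyl)oxy]dodeca-2,6,10-triene | CC(C)(C)[Si](C)(C)OC/C(C)=C\[C@H](O[Si](C(C)C)(C(C)C)C(C)C)C/C(C)=C\CC/C(C)=C/CCl
F5 | step 15 | (2Z,4R,6Z,10E)-12-chloro-2,6,10-trimethyl-4-[(triisopropylsilyl)oxy]dodeca-2,6,10-trien-1-ol | OC/C(C)=C\[C@H](O[Si](C(C)C)(C(C)C)C(C)C)C/C(C)=C\CC/C(C)=C/CCl
F6 | step 15 | (3Z,5R,7Z,11E)-3,7,11-trimethyl-5-[(triisopropylsilyl)oxy]-1-oxacyclotrideca-3,7,11-triene | O1C/C(C)=C\[C@H](O[Si](C(C)C)(C(C)C)C(C)C)C/C(C)=C\CC/C(C)=C/C1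
F7 | step 15 | (1(10)Z,4E,6S,7S,8R)-8-[(triisopropylsilyl)oxy]germacra-1(10),4,11-trien-6-ol | CC(C)[Si](C(C)C)(C(C)C)O[C@@H]1C/C(C)=C\CC/C(C)=C/[C@H](O)[C@@H]1C(C)=C
F8 | step 15 | (1(10)Z,4E,6S,7S,8R)-8-[(triisopropylsilyl)oxy]germacra-1(10),4-dien-6-ol | CC(C)[Si](C(C)C)(C(C)C)O[C@@H]1C/C(C)=C\CC/C(C)=C/[C@H](O)[C@@H]1C(C)C
F9 | step 15 | (1(10)Z,4E,6S,7S,8R)-6-[(4-methoxybenzyl)oxy]-8-[(triisopropylsilyl)oxy]germacra-1(10),4-diene | CC(C)[Si](C(C)C)(C(C)C)O[C@@H]1C/C(C)=C\CC/C(C)=C/[C@H](OCc2ccc(OC)cc2)[C@@H]1C(C)C
F10 | step 15 | (1(10)Z,4E,6S,7R,8R)-6-[(4-methoxybenzyl)oxy]germacra-1(10),4-dien-8-ol | O[C@@H]1C/C(C)=C\CC/C(C)=C/[C@H](OCc2ccc(OC)cc2)[C@@H]1C(C)C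
F11 | step 9 | racemic (2Z,6Z)-1-[(tert-butyldimethylsilyl)oxy]-2,6-dimethylundeca-2,6-dien-10-yn-4-ol | CC(C)(C)[Si](C)(C)OC/C(C)=C\C(O)C/C(C)=C\CCC#C
F12 | step 9 | (2Z,6Z)-1-[(tert-butyldimethylsilyl)oxy]-2,6-dimethylundeca-2,6-dien-10-yn-4-one | CC(C)(C)[Si](C)(C)OC/C(C)=C\C(=O)C/C(C)=C\CCC#C
F13 | step 14 | (2E,6Z,9S,10Z)-12-[(tert-butyldimethylsilyl)oxy]-3,7,11-trimethyl-9-[(triisopropylsilyl)oxy]dodeca-2,6,10-trien-1-yl acetate | CC(C)(C)[Si](C)(C)OC/C(C)=C\[C@@H](O[Si](C(C)C)(C(C)C)C(C)C)C/C(C)=C\CC/C(C)=C/COC(C)=O
F14 | step 14 | (2E,6Z,9S,10Z)-12-hydroxy-3,7,11-trimethyl-9-[(triisopropylsilyl)oxy]dodeca-2,6,10-trien-1-yl acetate | OC/C(C)=C\[C@@H](O[Si](C(C)C)(C(C)C)C(C)C)C/C(C)=C\CC/C(C)=C/COC(C)=O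
F15 | step 14 | (2E,6Z,9S,10Z)-12-chloro-3,7,11-trimethyl-9-[(triisopropylsilyl)oxy]dodeca-2,6,10-trien-1-yl acetate | ClC/C(C)=C\[C@@H](O[Si](C(C)C)(C(C)C)C(C)C)C/C(C)=C\CC/C(C)=C/COC(C)=O
F16 | step 14 | (2E,6Z,9S,10Z)-12-chloro-3,7,11-trimethyl-9-[(triisopropylsilyl)oxy]dodeca-2,6,10-trien-1-ol | ClC/C(C)=C\[C@@H](O[Si](C(C)C)(C(C)C)C(C)C)C/C(C)=C\CC/C(C)=C/CO
F17 | step 19 | (1(10)Z,4E,6S,7S)-6-[(4-methoxybenzyl)oxy]germacra-1(10),4-dien-8-one | O=C1C/C(C)=C\CC/C(C)=C/[C@H](OCc2ccc(OC)cc2)[C@@H]1C(C)C
F18 | step 21 | (1(10)Z,4S,5S,6R,7R,8R)-4,5-epoxy-6-[(4-methoxybenzyl)oxy]germacr-1(10)-en-8-yl 3,4,5-trimethoxybenzoate | COc1cc(C(=O)O[C@@H]2C/C(C)=C\CC[C@]3(C)O[C@H]3[C@H](OCc4ccc(OC)cc4)[C@@H]2C(C)C)cc(OC)c1OC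
A1 | alternative 1 | (1(10)Z,4E,7Z)-cyclodeca-1(10),4,7-triene with C6–OTBS, C7 isopropyl and C8–Bpin | CC(C)/C1=C(B2OC(C)(C)C(C)(C)O2)/C/C(C)=C\CC/C(C)=C/[C@@H]1O[Si](C)(C)C(C)(C)C
A2 | alternative 1 | isoprene | C=CC(C)=C
A3 | alternative 1 | tert-butyl{[(1E)-3-methylbuta-1,3-dien-1-yl]oxy}dimethylsilane | C=C(C)/C=C/O[Si](C)(C)C(C)(C)C
A4 | alternative 1 | 4,4,5,5-tetramethyl-2-(3-methylbut-1-yn-1-yl)-1,3,2-dioxaborolane | CC(C)C#CB1OC(C)(C)C(C)(C)O1
A5 | alternative 2 | (1(10)Z,4E)-6-[(tert-butyldimethylsilyl)oxy]germacra-1(10),4-dien-8-yl 3,4,5-trimethoxybenzoate | COc1cc(C(=O)O[C@@H]2C/C(C)=C\CC/C(C)=C/[C@H](O[Si](C)(C)C(C)(C)C)[C@@H]2C(C)C)cc(OC)c1OC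
A6 | alternative 2 | open-chain precursor: Z-alkenyl iodide at C1, terminal C2=C3 of a (4E)-diene, C6–OTBS, C7 isopropyl, C8 3,4,5-trimethoxybenzoate | COc1cc(C(=O)O[C@H](C/C(C)=C\I)[C@@H](C(C)C)[C@@H](O[Si](C)(C)C(C)(C)C)/C=C(C)/C=C)cc(OC)c1OC
A7 | alternative 3 | (Z)-cyclodec-1(10)-en-5-one with C4–OTES, C6–OTBS, C7 isopropyl and C8–OPMB | COc1ccc(CO[C@@H]2C/C(C)=C\CC[C@](C)(O[Si](CC)(CC)CC)C(=O)[C@H](O[Si](C)(C)C(C)(C)C)[C@@H]2C(C)C)cc1
A8 | alternative 3 | cis-fused eudesmane decalin: C5 tertiary alcohol cis to the C10 methyl, C1 mesylate trans to it, C4–OTES, C6–OTBS, C7 isopropyl, C8–OPMB | COc1ccc(CO[C@@H]2C[C@@]3(C)[C@@H](OS(C)(=O)=O)CC[C@](C)(O[Si](CC)(CC)CC)[C@@]3(O)[C@H](O[Si](C)(C)C(C)(C)C)[C@@H]2C(C)C)cc1
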